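The route rests on cutting ring A at A C2–C3 and A C1–C6, so that the doubly ortho-substituted depside ester never has to be made by acylation. In ring A the ester carbon C1 sits between the heptyl carbon C2 and the methoxy carbon C6, and C4 carries the other oxygen; a 2-ynoate can supply C1 and C2, and 1,1-dimethoxy-3-(trimethylsilyloxy)buta-1,3-diene supplies C3 to C6 with both oxygens in place. One thermal (4+2) cycloaddition, then loss of methanol and desilylation, builds all of ring A onto an ester link that already exists. The precursor is the dec-2-ynoate of the ring B phenol tert-butyl 2-heptyl-4-hydroxy-6-methoxybenzoate, its acid masked as a tert-butyl ester.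

Key step: step 7

Assumption: ring A is numbered from the ester-bearing carbon (C1) via the heptyl-bearing carbon (C2) to the methoxy-bearing carbon (C6), ring B likewise from its carboxyl carbon, and dec-2-ynoic acid is taken as a catalogue compound.

Step 1
Reactants: 1 2-methoxy-6-methylbenzoic acid; 2 1-bromohexane
Product: 4 2-heptyl-6-methoxybenzoic acid, via dilithium dianion 3 (not isolated)
Conditions: LiN(i-Pr)2 (2.2 equiv), THF, −78 to 0 °C; then 2, −78 °C to rt; aq. HCl work-up
Reagents that add atoms: none
Why: Two equivalents of amide base should give the carboxylate-stabilised benzylic anion (lateral lithiation of an o-toluic acid, both ring positions ortho to the carboxylate being blocked), which is C-alkylated by the primary bromide in an SN2 reaction.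

Step 2
Reactants: 4 2-heptyl-6-methoxybenzoic acid
Product: 5 tert-butyl 2-heptyl-6-methoxybenzoate
Conditions: tert-butyl 2,2,2-trichloroacetimidate (2 equiv), BF3·OEt2 (cat.), CH2Cl2/cyclohexane, rt
Reagents that add atoms: tert-butyl 2,2,2-trichloroacetimidate, CC(C)(C)OC(=N)C(Cl)(Cl)Cl
Why: Acid-catalysed O-tert-butylation with a trichloroacetimidate proceeds by attack of the carboxyl oxygen on a tert-butyl cation, so the two ortho substituents that would slow an addition–elimination esterification at the carbonyl should not matter.

Step 3
Reactants: 5 tert-butyl 2-heptyl-6-methoxybenzoate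
Product: 7 tert-butyl 2-heptyl-4-hydroxy-6-methoxybenzoate, via aryl pinacol boronate 6 (not isolated)
Conditions: [Ir(OMe)(cod)]2 (1.5 mol %), 4,4'-di-tert-butyl-2,2'-bipyridine (3 mol %), B2pin2 (1.0 equiv), THF, 80 °C; evaporate; then KHSO5 (as 2KHSO5·KHSO4·K2SO4), acetone/H2O, rt
Reagents that add atoms: bis(pinacolato)diboron, CC1(C)OB(OC1(C)C)B1OC(C)(C)C(C)(C)O1 (boron of intermediate 6 only); potassium peroxymonosulfate, [K+].[O-]S(=O)(=O)OO (the phenol oxygen)
Why: Iridium-catalysed aromatic C–H borylation is sterically governed and should pick C4–H, the only ring hydrogen of this 1,2,3-trisubstituted arene without an ortho neighbour, and the aryl boronate is then oxidised at the same carbon by peroxymonosulfate (one-pot C–H borylation–oxidation to a phenol).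

Step 4
Reactants: 7 tert-butyl 2-heptyl-4-hydroxy-6-methoxybenzoate; 8 dec-2-ynoic acid
Product: 9 tert-butyl 4-(dec-2-ynoyloxy)-2-heptyl-6-methoxybenzoate
Conditions: 8 (1.2 equiv), DCC (1.2 equiv), DMAP (0.1 equiv), CH2Cl2, 0 °C to rt
Reagents that add atoms: none
Why: Steglich esterification joins an unhindered phenol to an unhindered alkynoic acid through the O-acylisourea and acylpyridinium, and low temperature with only catalytic DMAP should keep conjugate addition to the ynoate in check.

Step 5
Reactants: 10 1,1-dimethoxyethene; 11 acetyl chloride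
Product: 12 4,4-dimethoxybut-3-en-2-one
Conditions: Et3N (1.1 equiv), Et2O, 0 °C to rt; filtration, distillation
Reagents that add atoms: none
Why: The nucleophilic methylene carbon of the ketene acetal is C-acylated by the acid chloride and the amine removes the proton from the resulting dialkoxycarbenium ion (acylation of a ketene acetal), giving a stabilised push–pull β,β-dimethoxy enone.

Step 6
Reactants: 12 4,4-dimethoxybut-3-en-2-one
Product: 14 1,1-dimethoxy-3-(trimethylsilyloxy)buta-1,3-diene, via lithium dienolate 13 (not isolated)
Conditions: LiN(i-Pr)2 (1.05 equiv), THF, −78 °C; Me3SiCl, −78 °C to rt; pentane, filtration, distillation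
Reagents that add atoms: chlorotrimethylsilane, C[Si](C)(C)Cl
Why: The acetyl methyl group is the only enolisable position, so kinetic deprotonation and O-silylation of the cross-conjugated enolate (silyl enol ether formation) should give the 2-silyloxydiene, isolated without aqueous contact.

Step 7
Reactants: 9 tert-butyl 4-(dec-2-ynoyloxy)-2-heptyl-6-methoxybenzoate; 14 1,1-dimethoxy-3-(trimethylsilyloxy)buta-1,3-diene
Product: 17 tert-butyl 2-heptyl-4-[(2-heptyl-4-hydroxy-6-methoxybenzoyl)oxy]-6-methoxybenzoate, via cyclohexa-1,4-diene cycloadduct 15 (not isolated), via aryl trimethylsilyl ether 16 (not isolated)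
Conditions: 14 (3 equiv), toluene, 110 °C, sealed tube; then 0.5 M aq. HCl, THF, rt
Reagents that add atoms: none
Why: The electron-rich diene and the electron-poor aryl ynoate should combine in a thermal, concerted but asynchronous (4+2) cycloaddition in which bonding runs ahead between the diene CH2 terminus and the heptyl-bearing β-carbon of the ynoate, the acetal carbon then closing onto the α-carbon. The closest known reaction type is the Diels–Alder benzannulation of 1,1-dialkoxy-3-silyloxybutadienes with acetylenic esters, which aromatise to 4-hydroxy-6-alkoxybenzoates. Ring A is closed as a six-membered carbocycle by intermolecular (4+2) cycloaddition that makes A C2–C3 and A C1–C6 together; cycloadduct 15 then aromatises by 1,4-elimination of methanol (an acetal methoxy group and a hydrogen of the ring CH2) to silyl ether 16, which dilute acid cleaves to phenol 17. No stereocentre arises, because the only sp3 ring atoms of 15 are CH2 and C(OMe)2. The selectivity needed is regiochemical and is secured by matched polarisation: the diene CH2 terminus is made nucleophilic by both the ketene acetal and the silyloxy group and the ynoate β-carbon is the electrophilic site, so methoxy should end at C6 beside the carbonyl and heptyl at C2. The aryl ester activates the triple bond more than an alkyl ester would, the excess diene traps the methanol set free, and neither ester should react under neutral thermal conditions or during the brief acidic work-up.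

Step 8
Reactants: 17 tert-butyl 2-heptyl-4-[(2-heptyl-4-hydroxy-6-methoxybenzoyl)oxy]-6-methoxybenzoate
Product: 18 tert-butyl 2-heptyl-4-[(2-heptyl-4,6-dimethoxybenzoyl)oxy]-6-methoxybenzoate
Conditions: MeI (2 equiv), K2CO3 (2 equiv), acetone, rt to 40 °C
Reagents that add atoms: iodomethane, CI
Why: Williamson O-methylation of the ring A phenoxide, the only acidic site, should be clean because the 2,6-disubstituted aryl benzoate is too hindered to be cleaved by carbonate in acetone.

Step 9
Reactants: 18 tert-butyl 2-heptyl-4-[(2-heptyl-4,6-dimethoxybenzoyl)oxy]-6-methoxybenzoate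
Product: 19 2-heptyl-4-[(2-heptyl-4,6-dimethoxybenzoyl)oxy]-6-methoxybenzoic acid
Conditions: CF3CO2H/CH2Cl2 (1:4), 0 °C to rt
Reagents that add atoms: none
Why: Acidolysis of the tert-butyl ester by alkyl–oxygen cleavage (loss of 2-methylpropene) should free the ring B acid without any nucleophile that could attack the depside ester, and the aryl methyl ethers are inert to trifluoroacetic acid.

Compound list
1 | 2-methoxy-6-methylbenzoic acid | Cc1cccc(OC)c1C(=O)O | starting material
2 | 1-bromohexane | CCCCCCBr | starting material
3 | dilithium dianion of 1 (lithium 2-(lithiomethyl)-6-methoxybenzoate) | [Li+].[Li+].[CH2-]c1cccc(OC)c1C(=O)[O-] | intermediate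
4 | 2-heptyl-6-methoxybenzoic acid | CCCCCCCc1cccc(OC)c1C(=O)O | intermediate
5 | tert-butyl 2-heptyl-6-methoxybenzoate | CCCCCCCc1cccc(OC)c1C(=O)OC(C)(C)C | intermediate
6 | tert-butyl 2-heptyl-6-methoxy-4-(4,4,5,5-tetramethyl-1,3,2-dioxaborolan-2-yl)benzoate | CCCCCCCc1cc(B2OC(C)(C)C(C)(C)O2)cc(OC)c1C(=O)OC(C)(C)C | intermediate
7 | tert-butyl 2-heptyl-4-hydroxy-6-methoxybenzoate | CCCCCCCc1cc(O)cc(OC)c1C(=O)OC(C)(C)C | intermediate
8 | dec-2-ynoic acid | CCCCCCCC#CC(=O)O | starting material
9 | tert-butyl 4-(dec-2-ynoyloxy)-2-heptyl-6-methoxybenzoate | CCCCCCCC#CC(=O)Oc1cc(CCCCCCC)c(C(=O)OC(C)(C)C)c(OC)c1 | intermediate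
10 | 1,1-dimethoxyethene | C=C(OC)OC | starting material
11 | acetyl chloride | CC(=O)Cl | starting material
12 | 4,4-dimethoxybut-3-en-2-one | CC(=O)C=C(OC)OC | intermediate
13 | lithium 4,4-dimethoxybuta-1,3-dien-2-olate | [Li+].C=C([O-])C=C(OC)OC | intermediate
14 | 1,1-dimethoxy-3-(trimethylsilyloxy)buta-1,3-diene | C=C(O[Si](C)(C)C)C=C(OC)OC | intermediate
15 | tert-butyl 2-heptyl-4-{[2-heptyl-6,6-dimethoxy-4-(trimethylsilyloxy)cyclohexa-1,4-diene-1-carbonyl]oxy}-6-methoxybenzoate | CCCCCCCC1=C(C(=O)Oc2cc(CCCCCCC)c(C(=O)OC(C)(C)C)c(OC)c2)C(OC)(OC)C=C(O[Si](C)(C)C)C1 | intermediate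
16 | tert-butyl 2-heptyl-4-{[2-heptyl-6-methoxy-4-(trimethylsilyloxy)benzoyl]oxy}-6-methoxybenzoate | CCCCCCCc1cc(O[Si](C)(C)C)cc(OC)c1C(=O)Oc1cc(CCCCCCC)c(C(=O)OC(C)(C)C)c(OC)c1 | intermediate
17 | tert-butyl 2-heptyl-4-[(2-heptyl-4-hydroxy-6-methoxybenzoyl)oxy]-6-methoxybenzoate | CCCCCCCc1cc(OC(=O)c2c(CCCCCCC)cc(O)cc2OC)cc(OC)c1C(=O)OC(C)(C)C | intermediate
18 | tert-butyl 2-heptyl-4-[(2-heptyl-4,6-dimethoxybenzoyl)oxy]-6-methoxybenzoate | CCCCCCCc1cc(OC(=O)c2c(CCCCCCC)cc(OC)cc2OC)cc(OC)c1C(=O)OC(C)(C)C | intermediate
19 | 2-heptyl-4-[(2-heptyl-4,6-dimethoxybenzoyl)oxy]-6-methoxybenzoic acid | CCCCCCCc1cc(OC(=O)c2c(CCCCCCC)cc(OC)cc2OC)cc(OC)c1C(=O)O | target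

Total step count: 9 steps.
Longest linear sequence: 7 steps (steps 1, 2, 3, 4, 7, 8 and 9, from compound 1); steps 5 and 6 form the two-step side branch to the diene.

Steps most likely to fail

1. Step 7. The cycloaddition may be slower than the thermal decay or adventitious hydrolysis of the diene. The diene may also add to the ynoate in a conjugate sense without closing the ring, or the methanol released may start to transesterify the aryl ester. The fallback gives up ring construction on the ester and makes the depside bond by acylation with a finished ring A acid. It sets out from 2 and 7 and comes back at 18. Commercial 2,4-dimethoxy-6-methylbenzoic acid (Cc1cc(OC)cc(OC)c1C(=O)O) would be deprotonated twice with LiN(i-Pr)2 as in step 1 to the dilithium dianion of 2,4-dimethoxy-6-methylbenzoic acid F1. Alkylation with 2 should give 2-heptyl-4,6-dimethoxybenzoic acid F2. Oxalyl chloride and catalytic DMF in CH2Cl2 would convert this into 2-heptyl-4,6-dimethoxybenzoyl chloride F3. This electron-rich aroyl chloride would acylate phenol 7 (Et3N, DMAP, CH2Cl2, or the sodium phenoxide made with NaH in THF) to give 18, from which step 9 follows unchanged.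

2. Step 3. The borylation may fail to discriminate fully between C4–H and C5–H next to the small methoxy group, and the electron-rich phenol may be over-oxidised in the one-pot oxidation. The fallback replaces C–H functionalisation by building ring B itself from acyclic pieces. It sets out from 8 and 14 and comes back at 7. Acid 8 would be esterified with tert-butyl 2,2,2-trichloroacetimidate (cat. BF3·OEt2) to tert-butyl dec-2-ynoate F4. Heating F4 with 14 in toluene should give tert-butyl 2-heptyl-6,6-dimethoxy-4-(trimethylsilyloxy)cyclohexa-1,4-diene-1-carboxylate F5. This loses methanol to tert-butyl 2-heptyl-6-methoxy-4-(trimethylsilyloxy)benzoate F6, and dilute acid then gives phenol 7. This is the same benzannulation applied to a plain alkyl ynoate, the substrate class for which it is established.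

3. Step 5. Acid-triggered polymerisation of the ketene acetal, or ketene formation from acetyl chloride and the amine, may outrun C-acylation. The fallback reaches the same enone by acylating a chloroalkene and then substituting at the vinylic carbon. It sets out from 11 and comes back at 12. AlCl3-mediated addition of 11 to 1,1-dichloroethene (C=C(Cl)Cl) in CH2Cl2 should give 4,4,4-trichlorobutan-2-one F7. This loses hydrogen chloride on distillation to 4,4-dichlorobut-3-en-2-one F8. Two successive addition–elimination reactions with NaOMe (2 equiv, Et2O, 0 °C) then give 12, ready for step 6.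

Further compounds
F1 | step 7 | dilithium dianion of 2,4-dimethoxy-6-methylbenzoic acid | [Li+].[Li+].[CH2-]c1cc(OC)cc(OC)c1C(=O)[O-]
F2 | step 7 | 2-heptyl-4,6-dimethoxybenzoic acid | CCCCCCCc1cc(OC)cc(OC)c1C(=O)O
F3 | step 7 | 2-heptyl-4,6-dimethoxybenzoyl chloride | CCCCCCCc1cc(OC)cc(OC)c1C(=O)Cl
F4 | step 3 | tert-butyl dec-2-ynoate | CCCCCCCC#CC(=O)OC(C)(C)C
F5 | step 3 | tert-butyl 2-heptyl-6,6-dimethoxy-4-(trimethylsilyloxy)cyclohexa-1,4-diene-1-carboxylate | CCCCCCCC1=C(C(=O)OC(C)(C)C)C(OC)(OC)C=C(O[Si](C)(C)C)C1
F6 | step 3 | tert-butyl 2-heptyl-6-methoxy-4-(trimethylsilyloxy)benzoate | CCCCCCCc1cc(O[Si](C)(C)C)cc(OC)c1C(=O)OC(C)(C)C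
F7 | step 5 | 4,4,4-trichlorobutan-2-one | CC(=O)CC(Cl)(Cl)Cl
F8 | step 5 | 4,4-dichlorobut-3-en-2-one | CC(=O)C=C(Cl)Cl
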